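**Retrosynthetic overview** (locants are those of the hexahydro-1-benzofuran-2-one core: O-1, C-2, C-3, C-3a, C-4 … C-7a)
1. Target 24 comes from diol 23 by double acetylation; 23 is cut in one operation at C-3a–C-7a and C-4–C-5 into the acyclic enol-triflate aldehyde 14 and the bromomethyl butenolide 20.
2. Enabling feature: C-3a of the cyclohexene is the β-carbon of the 3-methylidene γ-lactone and lies between two carbinol carbons, C-7a and C-4, so the lactone acyl group can sit on either oxygen. C-4 is therefore stored in 20 as the acetal carbon of a butenolide whose bromomethyl arm makes C-3a an allyl-metal γ-terminus; acyl migration from O-4 to O-7a then frees C-4 as an aldehyde for the C-5 alkenyl metal.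
3. Ring order: auxiliary butenolide (already in 20), then the γ-lactone by acyl relay, then the cyclohexene by alkenylchromium closure, the last two in step 12. The menthyl acetal controls C-3a, C-7a and C-4 and is erased in the same step.
4. 14 comes from (S)-3-methyloxan-2-one 6 and methyl 4,4-dimethoxybutanoate 7 (crossed Claisen, (E)-enol triflation, reduction, methacryloylation, hydrolysis); 6 comes from an auxiliary-controlled allylation and hydroboration.
5. 20 comes from the (5R)-menthyloxy butenolide 15 (α-bromination, Stille hydroxymethylation, Appel reaction).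

Key step: step 12

Assumption (chemistry): the crystalline acetal 15 of 5-hydroxyfuran-2(5H)-one with (−)-menthol is taken as a purchasable chiral building block.

Step 1
Reactants: 1 (4R)-4-benzyl-3-propanoyl-1,3-oxazolidin-2-one; 2 3-iodoprop-1-ene
Product: 3 (4R)-4-benzyl-3-[(2S)-2-methylpent-4-enoyl]-1,3-oxazolidin-2-one
Conditions: NaN(SiMe3)2, THF, −78 °C; then 2, −78 to −40 °C
Reagents that add atoms: none
Why: Evans asymmetric alkylation, in which the chelated (Z)-sodium enolate is allylated on the face away from the benzyl group and so sets the side-chain methyl centre as (S).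

Step 2
Reactants: 3 (4R)-4-benzyl-3-[(2S)-2-methylpent-4-enoyl]-1,3-oxazolidin-2-one
Product: 6 (3S)-3-methyloxan-2-one, via alkylborane 4 (not isolated), via hydroxy imide 5 (not isolated)
Conditions: 9-BBN, THF, 0 °C to rt; then H2O2, pH 7 phosphate buffer, 0 °C; then DBU (cat.), CH2Cl2, rt
Reagents that add atoms: hydrogen peroxide OO
Why: Anti-Markovnikov hydroboration–oxidation gives the primary alcohol, which lactonises onto the activated imide carbonyl (6-exo-trig acyl substitution) and releases the auxiliary without touching the α-stereocentre.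

Step 3
Reactants: 6 (3S)-3-methyloxan-2-one; 7 methyl 4,4-dimethoxybutanoate
Product: 8 methyl (4S)-2-(2,2-dimethoxyethyl)-7-hydroxy-4-methyl-3-oxoheptanoate
Conditions: LiN(i-Pr)2 and 7 (2.2 equiv each), THF, −78 °C; then 6, −78 to −30 °C; aq. NH4Cl
Reagents that add atoms: none
Why: Crossed Claisen condensation in which the lithium ester enolate opens the lactone at its carbonyl and the product is protected in the flask as its β-keto ester enolate, so the α-methyl centre of 6 should be kept and the C-2 epimers converge in step 5.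

Step 4
Reactants: 8 methyl (4S)-2-(2,2-dimethoxyethyl)-7-hydroxy-4-methyl-3-oxoheptanoate
Product: 9 methyl (4S)-7-[(tert-butyldimethylsilyl)oxy]-2-(2,2-dimethoxyethyl)-4-methyl-3-oxoheptanoate
Conditions: TBSCl, imidazole, DMF, rt
Reagents that add atoms: tert-butyldimethylsilyl chloride CC(C)(C)[Si](C)(C)Cl
Why: Standard silylation of the primary alcohol, which also pulls the hemiketal/hydroxy ketone equilibrium to the open chain.

Step 5
Reactants: 9 methyl (4S)-7-[(tert-butyldimethylsilyl)oxy]-2-(2,2-dimethoxyethyl)-4-methyl-3-oxoheptanoate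
Product: 10 methyl (2E,4S)-7-[(tert-butyldimethylsilyl)oxy]-2-(2,2-dimethoxyethyl)-4-methyl-3-[(trifluoromethanesulfonyl)oxy]hept-2-enoate
Conditions: Tf2O, aq. Me4NOH, toluene, 0 °C
Reagents that add atoms: trifluoromethanesulfonic anhydride O=S(=O)(OS(=O)(=O)C(F)(F)F)C(F)(F)F
Why: Stereoselective enol triflation of a 2-substituted β-keto ester under non-chelating (ammonium counter-ion) conditions, where dipole minimisation should place the enolate oxygen anti to the ester and so give the (E)-triflate with the triflate cis to the dimethoxyethyl arm.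

Step 6
Reactants: 10 methyl (2E,4S)-7-[(tert-butyldimethylsilyl)oxy]-2-(2,2-dimethoxyethyl)-4-methyl-3-[(trifluoromethanesulfonyl)oxy]hept-2-enoate
Product: 11 (2E,4S)-7-[(tert-butyldimethylsilyl)oxy]-2-(2,2-dimethoxyethyl)-1-hydroxy-4-methylhept-2-en-3-yl trifluoromethanesulfonate
Conditions: i-Bu2AlH (2.5 equiv), CH2Cl2, −78 °C; aq. sodium potassium tartrate
Reagents that add atoms: none
Why: 1,2-Reduction of the conjugated ester by the aluminium hydride gives the allylic alcohol, a reduction that enol triflates survive at low temperature.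

Step 7
Reactants: 11 (2E,4S)-7-[(tert-butyldimethylsilyl)oxy]-2-(2,2-dimethoxyethyl)-1-hydroxy-4-methylhept-2-en-3-yl trifluoromethanesulfonate; 12 2-methylprop-2-enoyl chloride
Product: 13 (2E,4S)-7-[(tert-butyldimethylsilyl)oxy]-2-(2,2-dimethoxyethyl)-4-methyl-3-[(trifluoromethanesulfonyl)oxy]hept-2-en-1-yl 2-methylprop-2-enoate
Conditions: Et3N, DMAP (cat.), CH2Cl2, 0 °C
Reagents that add atoms: none
Why: DMAP-catalysed acylation of the primary allylic alcohol installs the final methacrylate, so this oxygen never needs a protecting group.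

Step 8
Reactants: 13 (2E,4S)-7-[(tert-butyldimethylsilyl)oxy]-2-(2,2-dimethoxyethyl)-4-methyl-3-[(trifluoromethanesulfonyl)oxy]hept-2-en-1-yl 2-methylprop-2-enoate
Product: 14 (2E,4S)-7-hydroxy-4-methyl-2-(2-oxoethyl)-3-[(trifluoromethanesulfonyl)oxy]hept-2-en-1-yl 2-methylprop-2-enoate
Conditions: 1 M aq. HCl, THF, 0 °C to rt; used at once
Reagents that add atoms: water O
Why: Aqueous acid hydrolysis removes the dimethyl acetal and the primary silyl ether in one operation, while enol triflate and allylic ester are stable to it.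

Step 9
Reactants: 15 (5R)-5-{[(1R,2S,5R)-5-methyl-2-(propan-2-yl)cyclohexyl]oxy}furan-2(5H)-one
Product: 17 (5R)-3-bromo-5-{[(1R,2S,5R)-5-methyl-2-(propan-2-yl)cyclohexyl]oxy}furan-2(5H)-one, via dibromo lactone 16 (not isolated)
Conditions: Br2, CH2Cl2, 0 °C; then Et3N, 0 °C to rt
Reagents that add atoms: bromine BrBr
Why: Bromine addition to the butenolide alkene followed by E1cB loss of HBr through the acidic α-proton gives the α-bromo butenolide and leaves the acetal centre untouched.

Step 10
Reactants: 17 (5R)-3-bromo-5-{[(1R,2S,5R)-5-methyl-2-(propan-2-yl)cyclohexyl]oxy}furan-2(5H)-one; 18 (tributylstannyl)methanol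
Product: 19 (5R)-3-(hydroxymethyl)-5-{[(1R,2S,5R)-5-methyl-2-(propan-2-yl)cyclohexyl]oxy}furan-2(5H)-one
Conditions: Pd(PPh3)4 (5 mol %), 1,4-dioxane, 90 °C
Reagents that add atoms: none
Why: Stille cross-coupling of the α-bromo enoate with the hydroxymethyl stannane transfers CH2OH to C-3 of the butenolide.

Step 11
Reactants: 19 (5R)-3-(hydroxymethyl)-5-{[(1R,2S,5R)-5-methyl-2-(propan-2-yl)cyclohexyl]oxy}furan-2(5H)-one
Product: 20 (5R)-3-(bromomethyl)-5-{[(1R,2S,5R)-5-methyl-2-(propan-2-yl)cyclohexyl]oxy}furan-2(5H)-one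
Conditions: CBr4, PPh3, CH2Cl2, 0 °C
Reagents that add atoms: carbon tetrabromide BrC(Br)(Br)Br
Why: The Appel reaction converts the primary allylic alcohol into the bromide by SN2 displacement under neutral conditions that spare the pseudo-ester.

Step 12
Reactants: 14 (2E,4S)-7-hydroxy-4-methyl-2-(2-oxoethyl)-3-[(trifluoromethanesulfonyl)oxy]hept-2-en-1-yl 2-methylprop-2-enoate; 20 (5R)-3-(bromomethyl)-5-{[(1R,2S,5R)-5-methyl-2-(propan-2-yl)cyclohexyl]oxy}furan-2(5H)-one
Product: 23 [(3aR,4S,7aR)-4-hydroxy-5-[(2S)-5-hydroxypentan-2-yl]-3-methylidene-2-oxo-2,3,3a,4,7,7a-hexahydro-1-benzofuran-6-yl]methyl 2-methylprop-2-enoate, via hydroxy pseudo-ester 21 (not isolated), via formyl lactone 22 (not isolated)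
Conditions: CrCl2 (8 equiv), DMF, 0 °C to rt, 20 added over 2 h; then NiCl2 (5 mol %), high dilution, rt to 40 °C; aq. work-up
Reagents that add atoms: none
Why: Proposed new method: CrCl2 turns the allylic bromide of 20 into an allylchromium whose geometry is locked by the butenolide ring (acetal carbon trans to the CH2Cr group) and which adds through butenolide C-4 to the aldehyde of 14 in a chair transition state, as in the known Nozaki–Hiyama 2-(alkoxycarbonyl)allylation that makes α-methylene-γ-butyrolactones; this forms the C-3a–C-7a bond. The aldehyde should enter anti to the menthyloxy group (controls C-3a) and with its chain equatorial (anti adduct, controls C-7a). The chromium alkoxide of 21 then attacks the pseudo-ester carbonyl (5-exo-trig acyl transfer through a bicyclic ortho-ester), which closes the γ-lactone trans across C-3a–C-7a, opens the auxiliary ring and lets its hemiacetal lose menthol, so the formyl group of 22 appears only after the allylchromium is spent. After NiCl2 is added, zerovalent nickel inserts into the enol triflate, the alkenyl group passes to trivalent chromium and adds to that aldehyde (6-exo-trig Nozaki–Hiyama–Kishi closure of the cyclohexene, C-4–C-5 bond), a known way to close cycloalkenols from alkenyl triflates. C-4 is set in this closure, where the chromium-bound oxygen should sit pseudo-axial, cis to the C-3a–C-3 bond, to avoid A(1,2) strain with the branched C-5 substituent. The step needs chemoselectivity (allyl before alkenyl activation and no allylation of 22), secured by the nickel-free first stage and the slow addition of 20, and it needs the (E) alkene of 14, which holds the triflate cis to the aldehyde arm.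

Step 13
Reactants: 23 [(3aR,4S,7aR)-4-hydroxy-5-[(2S)-5-hydroxypentan-2-yl]-3-methylidene-2-oxo-2,3,3a,4,7,7a-hexahydro-1-benzofuran-6-yl]methyl 2-methylprop-2-enoate
Product: 24 [(3aS,4S,7aR)-4-(acetyloxy)-5-[(2S)-5-(acetyloxy)pentan-2-yl]-3-methylidene-2-oxo-2,3,3a,4,7,7a-hexahydro-1-benzofuran-6-yl]methyl 2-methylprop-2-enoate
Conditions: Ac2O, pyridine, DMAP (cat.), CH2Cl2, 0 °C to rt
Reagents that add atoms: acetic anhydride CC(=O)OC(C)=O
Why: DMAP-catalysed acetylation of the primary and the secondary allylic hydroxyl groups proceeds with retention and completes the target (the C-3a descriptor changes from R to S only because the CIP ranking changes on acetylation).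

**Compound list**
1 | (4R)-4-benzyl-3-propanoyl-1,3-oxazolidin-2-one | CCC(=O)N1[C@H](Cc2ccccc2)COC1=O | starting material
2 | 3-iodoprop-1-ene | C=CCI | starting material
3 | (4R)-4-benzyl-3-[(2S)-2-methylpent-4-enoyl]-1,3-oxazolidin-2-one | C=CC[C@H](C)C(=O)N1[C@H](Cc2ccccc2)COC1=O | intermediate
4 | (4R)-4-benzyl-3-[(2S)-5-(9-borabicyclo[3.3.1]nonan-9-yl)-2-methylpentanoyl]-1,3-oxazolidin-2-one | C[C@@H](CCCB1C2CCCC1CCC2)C(=O)N1[C@H](Cc2ccccc2)COC1=O | intermediate
5 | (4R)-4-benzyl-3-[(2S)-5-hydroxy-2-methylpentanoyl]-1,3-oxazolidin-2-one | C[C@@H](CCCO)C(=O)N1[C@H](Cc2ccccc2)COC1=O | intermediate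
6 | (3S)-3-methyloxan-2-one | O=C1OCCC[C@@H]1C | intermediate
7 | methyl 4,4-dimethoxybutanoate | COC(=O)CCC(OC)OC | starting material
8 | methyl (4S)-2-(2,2-dimethoxyethyl)-7-hydroxy-4-methyl-3-oxoheptanoate (C-2 epimers; partly as cyclic hemiketal) | COC(=O)C(CC(OC)OC)C(=O)[C@@H](C)CCCO | intermediate
9 | methyl (4S)-7-[(tert-butyldimethylsilyl)oxy]-2-(2,2-dimethoxyethyl)-4-methyl-3-oxoheptanoate | COC(=O)C(CC(OC)OC)C(=O)[C@@H](C)CCCO[Si](C)(C)C(C)(C)C | intermediate
10 | methyl (2E,4S)-7-[(tert-butyldimethylsilyl)oxy]-2-(2,2-dimethoxyethyl)-4-methyl-3-[(trifluoromethanesulfonyl)oxy]hept-2-enoate | COC(OC)C/C(C(=O)OC)=C(\OS(=O)(=O)C(F)(F)F)[C@@H](C)CCCO[Si](C)(C)C(C)(C)C | intermediate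
11 | (2E,4S)-7-[(tert-butyldimethylsilyl)oxy]-2-(2,2-dimethoxyethyl)-1-hydroxy-4-methylhept-2-en-3-yl trifluoromethanesulfonate | COC(OC)C/C(CO)=C(\OS(=O)(=O)C(F)(F)F)[C@@H](C)CCCO[Si](C)(C)C(C)(C)C | intermediate
12 | 2-methylprop-2-enoyl chloride | CC(=C)C(=O)Cl | starting material
13 | (2E,4S)-7-[(tert-butyldimethylsilyl)oxy]-2-(2,2-dimethoxyethyl)-4-methyl-3-[(trifluoromethanesulfonyl)oxy]hept-2-en-1-yl 2-methylprop-2-enoate | COC(OC)C/C(COC(=O)C(C)=C)=C(\OS(=O)(=O)C(F)(F)F)[C@@H](C)CCCO[Si](C)(C)C(C)(C)C | intermediate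
14 | (2E,4S)-7-hydroxy-4-methyl-2-(2-oxoethyl)-3-[(trifluoromethanesulfonyl)oxy]hept-2-en-1-yl 2-methylprop-2-enoate | O=CC/C(COC(=O)C(C)=C)=C(\OS(=O)(=O)C(F)(F)F)[C@@H](C)CCCO | intermediate
15 | (5R)-5-{[(1R,2S,5R)-5-methyl-2-(propan-2-yl)cyclohexyl]oxy}furan-2(5H)-one | O=C1C=C[C@H](O[C@@H]2C[C@H](C)CC[C@H]2C(C)C)O1 | starting material
16 | (3S,4S,5R)-3,4-dibromo-5-{[(1R,2S,5R)-5-methyl-2-(propan-2-yl)cyclohexyl]oxy}oxolan-2-one (expected all-trans dibromide) | O=C1[C@H](Br)[C@@H](Br)[C@H](O[C@@H]2C[C@H](C)CC[C@H]2C(C)C)O1 | intermediate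
17 | (5R)-3-bromo-5-{[(1R,2S,5R)-5-methyl-2-(propan-2-yl)cyclohexyl]oxy}furan-2(5H)-one | O=C1C(Br)=C[C@H](O[C@@H]2C[C@H](C)CC[C@H]2C(C)C)O1 | intermediate
18 | (tributylstannyl)methanol | CCCC[Sn](CCCC)(CCCC)CO | starting material
19 | (5R)-3-(hydroxymethyl)-5-{[(1R,2S,5R)-5-methyl-2-(propan-2-yl)cyclohexyl]oxy}furan-2(5H)-one | O=C1C(CO)=C[C@H](O[C@@H]2C[C@H](C)CC[C@H]2C(C)C)O1 | intermediate
20 | (5R)-3-(bromomethyl)-5-{[(1R,2S,5R)-5-methyl-2-(propan-2-yl)cyclohexyl]oxy}furan-2(5H)-one | O=C1C(CBr)=C[C@H](O[C@@H]2C[C@H](C)CC[C@H]2C(C)C)O1 | intermediate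
21 | (2E,4S)-7-hydroxy-2-[(2R)-2-hydroxy-2-{(2R,3S)-2-(menthyloxy)-4-methylidene-5-oxooxolan-3-yl}ethyl]-4-methyl-3-[(trifluoromethanesulfonyl)oxy]hept-2-en-1-yl 2-methylprop-2-enoate (menthyl = (1R,2S,5R)) | O=C1C(=C)[C@@H]([C@H](O)C/C(COC(=O)C(C)=C)=C(\OS(=O)(=O)C(F)(F)F)[C@@H](C)CCCO)[C@H](O[C@@H]2C[C@H](C)CC[C@H]2C(C)C)O1 | intermediate
22 | (2E,4S)-2-{[(2R,3S)-3-formyl-4-methylidene-5-oxooxolan-2-yl]methyl}-7-hydroxy-4-methyl-3-[(trifluoromethanesulfonyl)oxy]hept-2-en-1-yl 2-methylprop-2-enoate | O=C[C@H]1C(=C)C(=O)O[C@@H]1C/C(COC(=O)C(C)=C)=C(\OS(=O)(=O)C(F)(F)F)[C@@H](C)CCCO | intermediate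
23 | [(3aR,4S,7aR)-4-hydroxy-5-[(2S)-5-hydroxypentan-2-yl]-3-methylidene-2-oxo-2,3,3a,4,7,7a-hexahydro-1-benzofuran-6-yl]methyl 2-methylprop-2-enoate | C=C(C)C(=O)OCC1=C([C@@H](C)CCCO)[C@@H](O)[C@H]2C(=C)C(=O)O[C@@H]2C1 | intermediate
24 | [(3aS,4S,7aR)-4-(acetyloxy)-5-[(2S)-5-(acetyloxy)pentan-2-yl]-3-methylidene-2-oxo-2,3,3a,4,7,7a-hexahydro-1-benzofuran-6-yl]methyl 2-methylprop-2-enoate | C=C(C)C(=O)OCC1=C([C@@H](C)CCCOC(C)=O)[C@@H](OC(C)=O)[C@H]2C(=C)C(=O)O[C@@H]2C1 | target

**Step count:** 13 steps in total; longest linear sequence 10 steps (steps 1 to 8, then 12 and 13).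

**Steps most likely to fail**

Step 12 (proposed new method). The relay may be interrupted: the chromium alkoxide of 21 may not transfer the acyl group, or the freed β-formyl lactone 22 may epimerise or move its exocyclic double bond into the ring before the slow activation of the hindered triflate. The fallback sets out from 14 and 20 and comes back at 23, and it takes the cascade apart into three known operations in separate flasks. A zinc Barbier allylation (Zn, THF/aq. NH4Cl) gives 21 as an isolated alcohol. Camphorsulfonic acid (cat.) in CH2Cl2 at 0 °C then effects the transacylation and loss of menthol to give 22. Compound 22 is closed at once by a Nozaki–Hiyama–Kishi reaction (CrCl2, NiCl2 cat., DMF, high dilution) to give 23. This fallback makes no compound outside the list (F0).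

Step 5. Enolate geometry may be poorly controlled in the triflation: the hindered ketone may give the chelate-type (Z) isomer, which cannot close the ring. The fallback sets out from 6 and comes back at 11. It replaces the ester by a nitrile, which is linear, cannot chelate and is the smallest possible cis neighbour for the branched side chain, so sterics and dipoles both favour the needed geometry. Lithiated 4,4-dimethoxybutanenitrile (LiN(i-Pr)2, THF, −78 °C) is acylated by 6 to give (4S)-2-(2,2-dimethoxyethyl)-7-hydroxy-4-methyl-3-oxoheptanenitrile F1. TBSCl and imidazole give (4S)-7-[(tert-butyldimethylsilyl)oxy]-2-(2,2-dimethoxyethyl)-4-methyl-3-oxoheptanenitrile F2. Tf2O and i-Pr2NEt in CH2Cl2 at −78 °C should give (2E,4S)-7-[(tert-butyldimethylsilyl)oxy]-2-(2,2-dimethoxyethyl)-4-methyl-3-[(trifluoromethanesulfonyl)oxy]hept-2-enenitrile F3. Reduction with i-Bu2AlH and mild aqueous acid gives the enal (2E,4S)-7-[(tert-butyldimethylsilyl)oxy]-2-(2,2-dimethoxyethyl)-4-methyl-1-oxohept-2-en-3-yl trifluoromethanesulfonate F4. Luche reduction (NaBH4, CeCl3, MeOH) then gives 11.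

Step 3. Proton transfer from the lactone to the ester enolate may compete with addition, which would erode the α-methyl centre and leave conversion incomplete. The fallback sets out from 6 and comes back at 9. MeNH(OMe)·HCl and i-PrMgCl in THF at −20 °C open 6 to the Weinreb amide (2S)-5-hydroxy-N-methoxy-N,2-dimethylpentanamide F5. TBSCl and imidazole give (2S)-5-[(tert-butyldimethylsilyl)oxy]-N-methoxy-N,2-dimethylpentanamide F6. The lithium enolate of 7 is then acylated by F6, whose α-proton is less acidic and whose tetrahedral adduct is stable, to give 9 directly.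

**Further compounds**
F0 | step 12 | none | none
F1 | step 5 | (4S)-2-(2,2-dimethoxyethyl)-7-hydroxy-4-methyl-3-oxoheptanenitrile | N#CC(CC(OC)OC)C(=O)[C@@H](C)CCCO
F2 | step 5 | (4S)-7-[(tert-butyldimethylsilyl)oxy]-2-(2,2-dimethoxyethyl)-4-methyl-3-oxoheptanenitrile | N#CC(CC(OC)OC)C(=O)[C@@H](C)CCCO[Si](C)(C)C(C)(C)C
F3 | step 5 | (2E,4S)-7-[(tert-butyldimethylsilyl)oxy]-2-(2,2-dimethoxyethyl)-4-methyl-3-[(trifluoromethanesulfonyl)oxy]hept-2-enenitrile | COC(OC)C/C(C#N)=C(\OS(=O)(=O)C(F)(F)F)[C@@H](C)CCCO[Si](C)(C)C(C)(C)C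
F4 | step 5 | (2E,4S)-7-[(tert-butyldimethylsilyl)oxy]-2-(2,2-dimethoxyethyl)-4-methyl-1-oxohept-2-en-3-yl trifluoromethanesulfonate | COC(OC)C/C(C=O)=C(\OS(=O)(=O)C(F)(F)F)[C@@H](C)CCCO[Si](C)(C)C(C)(C)C
F5 | step 3 | (2S)-5-hydroxy-N-methoxy-N,2-dimethylpentanamide | CON(C)C(=O)[C@@H](C)CCCO
F6 | step 3 | (2S)-5-[(tert-butyldimethylsilyl)oxy]-N-methoxy-N,2-dimethylpentanamide | CON(C)C(=O)[C@@H](C)CCCO[Si](C)(C)C(C)(C)C
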